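Once the feed is in, two sums stay fixed in a stirred flask as long as L, Q, J and D are what the L becomes, counted per starting volume: [L] + [Q] + [J] + [D] equals the L charged, and [G] + [Q] + [J] + two times [D] equals the G charged, as a mono adduct holds one G and D holds two. Subtract them at the moment G is gone and the mono adducts drop out: D less L, in parts of the L charged, equals charged [G] over charged [L], less one. I call this the stop gap, here 0 percentage points.

| flask | L | G | remark | time |
|---|---|---|---|---|
| maple | 0.65 M (fed, over 25 min) | 1.3 M | run made earlier; the fed solution adds 0.10 times the starting volume |  |
| elm | 0.98 M (fed, over 25 min) | 1.3 M | run made earlier; the fed solution adds 0.10 times the starting volume |  |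
| flask | 1.3 M (fed, over 25 min) | 1.30 M | the fed solution adds 0.10 times the starting volume | 8.0 h |

- maple (time / h: L / %, Q / %, J / %): 1.00: 0, 1, 31; 2.00: 0, 1, 18; 3.00: 0, 2, 14; 4.00: 0, 2, 15; 5.00: 1, 0, 3; 6.00: 0, 0, 11
- elm (time / h: L / %, Q / %, J / %): 0.417: 27, 9, 33; 1.33: 10, 11, 41; 2.50: 5, 6, 39; 4.00: 6, 10, 39; 5.00: 7, 8, 41; 6.00: 5, 8, 39

(standard deviation of a reading: 2 percentage points)

- charges are per starting volume, the dose included; the dosed solution carries all of it

* amount of L at 8.0 h, in percent of the L charged
* amount of Q at 8.0 h, in percent of the L charged
* amount of J at 8.0 h, in percent of the L charged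
* amount of D at 8.0 h, in percent of the L charged

I build the flask up step by step. First comes the main step, L + G to a mono adduct: 1.3 M of L meets 1.30 M of G, one for one, so on this step by itself the charges leave 0 M over. J runs ahead of Q, 3.67 to one in the first elm reading.

Then I add G on the adducts, which makes D. G is now the limiting reagent, on these steps each D leaves one L unreacted, and the stop gap of 0 points says that with these steps D and L end level in the flask.

The elm run tests this. Its stop gap, which D less L should show if G is gone there, is 33 points, while D taken as what the readings lack, less L, averages 40 points over its last three readings. That leaves the rest of the scheme an excess of 7 points, a reading with a scatter of 2 points on each figure behind it, so I suspect something outside my two sums. My own reckoning for the flask is therefore D above L by about that excess, not level.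

The forecast differs, with L 20 %, Q 11 %, J 47 % and D 22 %, on the ground that the flask “stalls when G is spent, which means L ≈ D”.

The flask gives L 14.6 %, Q 3.35 %, J 37.2 % and D 24.7 %.

    L + G → Q (k = 0.140 L mol⁻¹ min⁻¹)
    L + G → J (k = 0.260 L mol⁻¹ min⁻¹)
    G + Q → D (k = 0.150 L mol⁻¹ min⁻¹)
    G + J → D (k = 0.0510 L mol⁻¹ min⁻¹)
    L + Q → Z (k = 0.0140 L mol⁻¹ min⁻¹)

Against the stop gap of 0 points, D stands 10 points above L in the flask, which matches the net turnover of L + Q to Z, 10.1 % of the L charged, a step that spends no new G. In the flask the half-life of Q toward D, 0.059 h with G as charged, is shorter than its 0.63 h toward Z with the whole charge of L at once, but G stands at 0 % by 4.00 h, and from there to 8.00 h Z, which counts as two in each percentage, rises from 14.4 % to 20.2 % while D stands at 24.7 %. With 2.2 M of G the stop gap is 69 points, and that neighbour flask ends with G at 0 %, D less L at 70 points and Z at 0.866 %.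

(The data are simulated on assumed constants; the scatter is artificial.)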